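The pitfall in this flask is to start the coupling clock at time zero. At the start none of the solid partner is in solution, and it has to dissolve before it can react as fresh partner.

- south-west: starting material 0.050 M; solid partner 0.900 equiv; capture agent 1.00 mM; gas 1.8 mM (held); time 2.5 h
- south: starting material 0.050 M; solid partner 0.900 equiv; capture agent 1.00 mM; gas 1.8 mM (held); time 5.0 h

- which of these there is most of at the end, counted by the starting material in it, south-west (starting material / product / open intermediate)
- which of these there is most of at the end, counted by the starting material in it, south (starting material / product / open intermediate)
- the largest of these amounts at the end, in percent of the starting material charged, south-west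
- the largest of these amounts at the end, in percent of the starting material charged, south

The solid partner is the limiting reagent, since its charge of 45.0 mM is below the 0.050 M of starting material. At its fastest it dissolves at 0.312 mM min⁻¹, so I get a feed time F = 144 min. With both intermediates at full strength, the coupling constant 0.58 M⁻¹ min⁻¹ and the charge 0.050 M give a coupling time C = 34.5 min. I keep these two times. In south-west, with the concentrations as charged, the half-life of reagent by its reaction with starting material alone is 0.55 min, much shorter than F. In south-west, with the capture agent as charged, the half-life of second intermediate by capture alone is 7.2 h, longer than the run time of south. F/C is 4.17, so I reckon with both F and C.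

I solve the two ends and join them. Late on, I take the feed as over and a fraction x/(1+x) of the partner as coupled, where x is the time on the coupling clock divided by C. Early on, I take both intermediates as climbing in straight lines. The coupling rate, which goes with both together, then climbs as time squared, and over F that is worth a third of F at full strength. So the feed counts as a dead time L = 96.2 min, and the clock starts there.

This gives x = 1.56 for south-west and x = 5.91 for south. My reckoning is product at 54.9% in south-west, and product at 77.0% in south.

The forecast says product at 52% in south-west and product at 78% in south, adding “the rate falls off well before that”. Mine is higher in south-west and lower in south.

    starting material + reagent → open intermediate (k1 = 25 M⁻¹ min⁻¹)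
    reagent + fresh partner → second intermediate (k2 = 1200 M⁻¹ min⁻¹)
    open intermediate + second intermediate → product (k3 = 0.58 M⁻¹ min⁻¹)
    solid partner ⇌ fresh partner, rate k4*(cs4 - [fresh partner]) while solid is left; crystals form when [fresh partner] > cs4 (cs4 = 13 mM, k4 = 0.024 min⁻¹)
    second intermediate + capture agent → trapped intermediate (k5 = 1.6 M⁻¹ min⁻¹)
    gas ⇌ reagent, rate k6*(csat - [reagent]) (k6 = 0.69 min⁻¹, csat = 1.8 mM)

The flask gives product at 52.5% in south-west and product at 78.3% in south, so the forecast holds. South-west still has 49.5% of its solid partner at 1.25 h. The product in south moves by 6 points at 0.804 equiv or 1.02 equiv of solid partner, or at 3.86 h or 8.08 h of time, the rest held. With L, the clock for south-west at 25.0 h reads x = 40.7, which gives 87.8%; the flask gives 87.9%.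

For the reading of south-west at 4.0 h, L gives x = 4.17 and so 72.6% product. The computed flask holds 73.3%.

(The numbers of this flask are those of an exercise; the result is computed.)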